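A direct plan would build ring C last through the C3–C4 bond: a doubly O-benzylated 3-benzylsalicylaldehyde A1 would be O-alkylated
with the racemic β-chloro-α-keto ester A2 to give aryl ether A3, and a chiral carbene catalyst would close A3 by a crossed benzoin
reaction with dynamic kinetic resolution to the 3-hydroxy-3-carboxylate A4; deallylation, decarboxylation and hydrogenolysis would follow.
Its weakest steps would be:
- the double O-benzylation leading to A1, because the two chelated ortho hydroxyls differ only by the neighbouring benzyl group, so the 6-benzyl series would leak in;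
- the benzoin closure of A3, because it would need catalyst control of the keto face together with racemisation of the aryloxy centre in a substrate that can expel aryloxide;
- the excision of the ester from A4, because it adds length without complexity and would leave C3 to equilibration through an oxidation-prone enediol.

The route rests on cutting the C2–C1′ bond between ring C and ring B. Because C2 is the unsubstituted β-carbon of the C4 ketone in a chromone, a flat, achiral 8-benzylchromone can take up ring B by rhodium-catalysed enantioselective conjugate arylation, which joins the last fragment and sets C2 in one operation; C3 then follows from C2 by a Rubottom oxidation. Ring A is made unambiguous by symmetry: the formyl carbon of the starting aldehyde marks the para oxygen, then becomes the benzylic CH2, so only the hydroxyl beside the benzyl group can close ring C. Hydroxyl differentiation between two chelated positions, hindered phenol alkylation, carbene catalysis and the sacrificial ester all disappear.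

Key step: step 6

Assumption: the (S)-diphosphine of step 6 is taken to deliver the aryl group to the C2 face that gives the (2S)-flavanone; if the sense were opposite, the (R)-ligand would be used with no other change.

Step 1
Reactants: 1 2,4,6-trihydroxybenzaldehyde
Product: 2 4-(benzyloxy)-2,6-dihydroxybenzaldehyde
Conditions: BnBr (1.0 equiv), CsHCO3 (1.2 equiv), MeCN, 60 °C
Reagents that add atoms: benzyl bromide, BrCc1ccccc1
Why: Williamson etherification with a weak base should alkylate the para hydroxyl first, because it is the only one not tied up in a hydrogen bond to the formyl group, so the two chelated ortho hydroxyls stay free and the product keeps its mirror symmetry; no stereocentre.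

Step 2
Reactants: 2 4-(benzyloxy)-2,6-dihydroxybenzaldehyde; 3 4-(benzyloxy)phenylmagnesium bromide
Product: 5 5-(benzyloxy)-2-[4-(benzyloxy)benzyl]benzene-1,3-diol, via diarylcarbinol 4 (not isolated)
Conditions: 3 (3.3 equiv), THF, 0 °C to rt; then CH2Cl2, Et3SiH (3 equiv), CF3CO2H (10 equiv), 0 °C
Reagents that add atoms: none
Why: Grignard addition to the aldehyde (two further equivalents are spent on the phenols) followed by ionic hydrogenation, in which acid ionises the doubly ortho-hydroxylated diarylcarbinol to a quinone-methide-like cation that triethylsilane reduces, should turn the formyl carbon into the diarylmethane CH2 flanked by two equivalent hydroxyls; the racemic carbinol centre is removed.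

Step 3
Reactants: 5 5-(benzyloxy)-2-[4-(benzyloxy)benzyl]benzene-1,3-diol
Product: 7 1-{6-(benzyloxy)-3-[4-(benzyloxy)benzyl]-2,4-dihydroxyphenyl}ethan-1-one, via ketiminium chloride 6 (not isolated)
Conditions: MeCN (5 equiv), ZnCl2 (1.2 equiv), HCl (g), Et2O, 0 °C; then H2O, 90 °C
Reagents that add atoms: acetonitrile, CC#N; water, O
Why: Houben–Hoesch acylation at one of the two equivalent free ring positions and hydrolysis of the ketiminium salt can give only one ketone, whose single ortho hydroxyl is the one next to the benzyl group because the other ortho oxygen is already benzylated; no stereocentre.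

Step 4
Reactants: 7 1-{6-(benzyloxy)-3-[4-(benzyloxy)benzyl]-2,4-dihydroxyphenyl}ethan-1-one
Product: 8 1-{4,6-bis(benzyloxy)-3-[4-(benzyloxy)benzyl]-2-hydroxyphenyl}ethan-1-one
Conditions: BnBr (1.05 equiv), K2CO3 (1.2 equiv), acetone, 50 °C
Reagents that add atoms: benzyl bromide, BrCc1ccccc1
Why: Williamson etherification should take place only at the para hydroxyl, since the ortho hydroxyl is locked in a hydrogen bond to the acetyl group and shielded by the benzyl substituent; no stereocentre.

Step 5
Reactants: 8 1-{4,6-bis(benzyloxy)-3-[4-(benzyloxy)benzyl]-2-hydroxyphenyl}ethan-1-one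
Product: 10 5,7-bis(benzyloxy)-8-[4-(benzyloxy)benzyl]-4H-chromen-4-one, via enaminone 9 (not isolated)
Conditions: Me2NCH(OMe)2 (3 equiv), toluene, 100 °C; then aq. HCl (2 M), CH2Cl2, 40 °C
Reagents that add atoms: N,N-dimethylformamide dimethyl acetal, COC(OC)N(C)C
Why: Condensation of the methyl ketone with the amide acetal gives the enaminone, and acid promotes 6-endo addition of the free ortho hydroxyl to its β-carbon with loss of dimethylamine (enaminone route to chromones), which closes ring C through O1–C2 with the benzyl group necessarily at C8; no stereocentre.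

Step 6
Reactants: 10 5,7-bis(benzyloxy)-8-[4-(benzyloxy)benzyl]-4H-chromen-4-one; 11 4-(tert-butyldimethylsilyloxy)phenylboronic acid
Product: 12 (2S)-5,7-bis(benzyloxy)-8-[4-(benzyloxy)benzyl]-2-[4-(tert-butyldimethylsilyloxy)phenyl]chroman-4-one
Conditions: 11 (3 equiv), [RhCl(C2H4)2]2 (2.5 mol%), (S)-2,2′-bis[bis(3,4,5-trifluorophenyl)phosphino]-6,6′-dimethoxy-1,1′-biphenyl (5.5 mol%), KOH (10 mol%), toluene/H2O (10:1), 25 °C
Reagents that add atoms: none
Why: Transmetallation of the boronic acid to the hydroxo complex of monovalent rhodium gives an arylrhodium species that coordinates the C2=C3 bond of the chromone and inserts it enantioface-selectively, placing the aryl group on C2 and rhodium on the oxa-π-allyl unit, which water protonates to release the flavanone and regenerate the hydroxo complex. The closest known reaction is the rhodium-catalysed asymmetric 1,4-addition of arylboronic acids to chromones that gives flavanones. No ring is closed; the step forms the C2–C1′ bond that joins ring B to the finished A/C core. The only new stereocentre, C2, is set (S) by the chiral diphosphine, which differentiates the two faces of the flat pyranone. The step needs 1,4- over 1,2-addition and survival of ring C: C2 carries only hydrogen, so insertion is unhindered, the electron-poor diphosphine speeds insertion into the electron-rich enone, and the nearly neutral aqueous medium protonates the rhodium enolate before it can expel the C8a aryloxide.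

Step 7
Reactants: 12 (2S)-5,7-bis(benzyloxy)-8-[4-(benzyloxy)benzyl]-2-[4-(tert-butyldimethylsilyloxy)phenyl]chroman-4-one
Product: 15 (2R,3R)-5,7-bis(benzyloxy)-8-[4-(benzyloxy)benzyl]-3-hydroxy-2-(4-hydroxyphenyl)chroman-4-one, via silyl enol ether 13 (not isolated), via silyloxy epoxide 14 (not isolated)
Conditions: Me3SiOTf (1.3 equiv), Et3N (2 equiv), CH2Cl2, 0 °C, then pentane and filtration; dimethyldioxirane (1.2 equiv) in acetone, CH2Cl2, −40 °C; then HF·pyridine, THF, 0 °C to rt
Reagents that add atoms: dimethyldioxirane, CC1(C)OO1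
Why: Rubottom oxidation, in which soft enolisation gives the silyl enol ether without a free enolate (so ring C cannot open), dimethyldioxirane epoxidises C3=C4 from the face opposite the C2 aryl group, and fluoride opens the silyloxy epoxide to the ketol and cleaves the aryl silyl ether in the same operation, so that C3 is set (R), 2,3-trans, by substrate control from C2 in what is also the more stable diequatorial arrangement.

Step 8
Reactants: 15 (2R,3R)-5,7-bis(benzyloxy)-8-[4-(benzyloxy)benzyl]-3-hydroxy-2-(4-hydroxyphenyl)chroman-4-one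
Product: 16 (2R,3R)-3,5,7-trihydroxy-8-(4-hydroxybenzyl)-2-(4-hydroxyphenyl)chroman-4-one
Conditions: H2 (1 atm), Pd/C (10 wt% Pd), EtOAc/MeOH, rt
Reagents that add atoms: none
Why: Hydrogenolysis of the three aryl benzyl ethers over palladium under neutral conditions should leave the C4 ketone, the diarylmethane and the C2–O1 bond intact and expose neither stereocentre to acid or base.

**Compound list**
1 | 2,4,6-trihydroxybenzaldehyde | O=Cc1c(O)cc(O)cc1O | starting material
2 | 4-(benzyloxy)-2,6-dihydroxybenzaldehyde | O=Cc1c(O)cc(OCc2ccccc2)cc1O | intermediate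
3 | 4-(benzyloxy)phenylmagnesium bromide | Br[Mg]c1ccc(OCc2ccccc2)cc1 | starting material
4 | 5-(benzyloxy)-2-{[4-(benzyloxy)phenyl](hydroxy)methyl}benzene-1,3-diol (racemic; not isolated) | OC(c1ccc(OCc2ccccc2)cc1)c1c(O)cc(OCc2ccccc2)cc1O | intermediate
5 | 5-(benzyloxy)-2-[4-(benzyloxy)benzyl]benzene-1,3-diol | Oc1cc(OCc2ccccc2)cc(O)c1Cc1ccc(OCc2ccccc2)cc1 | intermediate
6 | 1-{6-(benzyloxy)-3-[4-(benzyloxy)benzyl]-2,4-dihydroxyphenyl}ethan-1-iminium chloride (not isolated) | CC(=[NH2+])c1c(O)c(Cc2ccc(OCc3ccccc3)cc2)c(O)cc1OCc1ccccc1.[Cl-] | intermediate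
7 | 1-{6-(benzyloxy)-3-[4-(benzyloxy)benzyl]-2,4-dihydroxyphenyl}ethan-1-one | CC(=O)c1c(O)c(Cc2ccc(OCc3ccccc3)cc2)c(O)cc1OCc1ccccc1 | intermediate
8 | 1-{4,6-bis(benzyloxy)-3-[4-(benzyloxy)benzyl]-2-hydroxyphenyl}ethan-1-one | CC(=O)c1c(O)c(Cc2ccc(OCc3ccccc3)cc2)c(OCc2ccccc2)cc1OCc1ccccc1 | intermediate
9 | (E)-1-{4,6-bis(benzyloxy)-3-[4-(benzyloxy)benzyl]-2-hydroxyphenyl}-3-(dimethylamino)prop-2-en-1-one (not isolated) | CN(C)/C=C/C(=O)c1c(O)c(Cc2ccc(OCc3ccccc3)cc2)c(OCc2ccccc2)cc1OCc1ccccc1 | intermediate
10 | 5,7-bis(benzyloxy)-8-[4-(benzyloxy)benzyl]-4H-chromen-4-one | O=c1ccoc2c(Cc3ccc(OCc4ccccc4)cc3)c(OCc3ccccc3)cc(OCc3ccccc3)c12 | intermediate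
11 | 4-(tert-butyldimethylsilyloxy)phenylboronic acid | CC(C)(C)[Si](C)(C)Oc1ccc(B(O)O)cc1 | starting material
12 | (2S)-5,7-bis(benzyloxy)-8-[4-(benzyloxy)benzyl]-2-[4-(tert-butyldimethylsilyloxy)phenyl]chroman-4-one | O=C1c2c(OCc3ccccc3)cc(OCc3ccccc3)c(Cc3ccc(OCc4ccccc4)cc3)c2O[C@H](c2ccc(O[Si](C)(C)C(C)(C)C)cc2)C1 | intermediate
13 | {[(2S)-5,7-bis(benzyloxy)-8-[4-(benzyloxy)benzyl]-2-[4-(tert-butyldimethylsilyloxy)phenyl]-2H-chromen-4-yl]oxy}trimethylsilane (not isolated) | C[Si](C)(C)OC1=C[C@@H](c2ccc(O[Si](C)(C)C(C)(C)C)cc2)Oc2c1c(OCc1ccccc1)cc(OCc1ccccc1)c2Cc1ccc(OCc2ccccc2)cc1 | intermediate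
14 | (2R,3R,4R)-5,7-bis(benzyloxy)-8-[4-(benzyloxy)benzyl]-2-[4-(tert-butyldimethylsilyloxy)phenyl]-3,4-epoxy-4-(trimethylsilyloxy)chromane (oxirane oxygen trans to the C2 aryl group; not isolated) | C[Si](C)(C)O[C@@]12O[C@@H]1[C@@H](c1ccc(O[Si](C)(C)C(C)(C)C)cc1)Oc1c2c(OCc2ccccc2)cc(OCc2ccccc2)c1Cc1ccc(OCc2ccccc2)cc1 | intermediate
15 | (2R,3R)-5,7-bis(benzyloxy)-8-[4-(benzyloxy)benzyl]-3-hydroxy-2-(4-hydroxyphenyl)chroman-4-one | O=C1c2c(OCc3ccccc3)cc(OCc3ccccc3)c(Cc3ccc(OCc4ccccc4)cc3)c2O[C@H](c2ccc(O)cc2)[C@H]1O | intermediate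
16 | (2R,3R)-3,5,7-trihydroxy-8-(4-hydroxybenzyl)-2-(4-hydroxyphenyl)chroman-4-one | O=C1c2c(O)cc(O)c(Cc3ccc(O)cc3)c2O[C@H](c2ccc(O)cc2)[C@H]1O | target

Total step count: 8. Longest linear sequence: 8 steps (1 to 16); 3 and 11 are purchased.

Steps most likely to fail:

1. Step 6. Insertion into the electron-rich, 5-alkoxy-substituted enone may be slower than protodeboronation of the electron-rich boronic acid, and hydroxide-induced opening of the pyranone or retro-oxa-Michael equilibration of the product could erode conversion and enantiopurity. The fallback sets out from 8 and uses a chalcone epoxide instead of a conjugate arylation. Claisen–Schmidt condensation of 8 with 4-(methoxymethoxy)benzaldehyde (KOH, EtOH) would give (E)-1-{4,6-bis(benzyloxy)-3-[4-(benzyloxy)benzyl]-2-hydroxyphenyl}-3-[4-(methoxymethoxy)phenyl]prop-2-en-1-one F1. Capping of the chelated hydroxyl (MOMCl, NaH, DMF) would give (E)-1-{4,6-bis(benzyloxy)-3-[4-(benzyloxy)benzyl]-2-(methoxymethoxy)phenyl}-3-[4-(methoxymethoxy)phenyl]prop-2-en-1-one F2. Juliá–Colonna epoxidation (poly-L-leucine, urea–H2O2, DBU, THF) would give {4,6-bis(benzyloxy)-3-[4-(benzyloxy)benzyl]-2-(methoxymethoxy)phenyl}{(2R,3S)-3-[4-(methoxymethoxy)phenyl]oxiran-2-yl}methanone F3. HCl in MeOH would then remove both acetals and let the freed ortho hydroxyl open the oxirane at the benzylic carbon (6-endo), so that the route is rejoined at 15 with steps 6 and 7 bypassed.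

2. Step 7. Epoxidation may show incomplete facial selectivity, the oxidant may attack the electron-rich rings or benzylic positions, and ring C may open to the chalcone during enolisation or desilylation. The fallback sets out from 12 and oxidises the ketone directly instead of its enol ether. α-Acetoxylation with Pb(OAc)4 (BF3·OEt2, AcOH/benzene, rt) would give (2R,3R)-5,7-bis(benzyloxy)-8-[4-(benzyloxy)benzyl]-2-[4-(tert-butyldimethylsilyloxy)phenyl]-4-oxochroman-3-yl acetate F4, the trans isomer being expected from delivery of acetate opposite the C2 aryl group. Acid-catalysed methanolysis of the acetate (HCl, MeOH, rt) and cleavage of the aryl silyl ether (KHF2, MeOH) would rejoin the route at 15.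

3. Step 2. Addition to the sparingly soluble magnesium bis-phenoxide may stall, and during the ionic reduction the stabilised cation may alkylate the electron-rich resorcinol ring of product already formed, giving oligomers. The fallback sets out from 2 and forms the diarylmethane without a carbinol or acid. Condensation with 4-methylbenzenesulfonohydrazide (MeOH, rt) would give N′-[(E)-4-(benzyloxy)-2,6-dihydroxybenzylidene]-4-methylbenzenesulfonohydrazide F5. Base-promoted reductive coupling of F5 with 4-(benzyloxy)phenylboronic acid (K2CO3, 1,4-dioxane, 110 °C), through the diazo compound and a benzylic boronic acid that protodeboronates, would rejoin the route at 5.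

**Further compounds**
F1 | step 6 | (E)-1-{4,6-bis(benzyloxy)-3-[4-(benzyloxy)benzyl]-2-hydroxyphenyl}-3-[4-(methoxymethoxy)phenyl]prop-2-en-1-one | COCOc1ccc(/C=C/C(=O)c2c(O)c(Cc3ccc(OCc4ccccc4)cc3)c(OCc3ccccc3)cc2OCc2ccccc2)cc1
F2 | step 6 | (E)-1-{4,6-bis(benzyloxy)-3-[4-(benzyloxy)benzyl]-2-(methoxymethoxy)phenyl}-3-[4-(methoxymethoxy)phenyl]prop-2-en-1-one | COCOc1ccc(/C=C/C(=O)c2c(OCOC)c(Cc3ccc(OCc4ccccc4)cc3)c(OCc3ccccc3)cc2OCc2ccccc2)cc1
F3 | step 6 | {4,6-bis(benzyloxy)-3-[4-(benzyloxy)benzyl]-2-(methoxymethoxy)phenyl}{(2R,3S)-3-[4-(methoxymethoxy)phenyl]oxiran-2-yl}methanone | O=C([C@@H]1O[C@H]1c1ccc(OCOC)cc1)c1c(OCOC)c(Cc2ccc(OCc3ccccc3)cc2)c(OCc2ccccc2)cc1OCc1ccccc1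
F4 | step 7 | (2R,3R)-5,7-bis(benzyloxy)-8-[4-(benzyloxy)benzyl]-2-[4-(tert-butyldimethylsilyloxy)phenyl]-4-oxochroman-3-yl acetate | O=C1c2c(OCc3ccccc3)cc(OCc3ccccc3)c(Cc3ccc(OCc4ccccc4)cc3)c2O[C@H](c2ccc(O[Si](C)(C)C(C)(C)C)cc2)[C@H]1OC(C)=O
F5 | step 2 | N′-[(E)-4-(benzyloxy)-2,6-dihydroxybenzylidene]-4-methylbenzenesulfonohydrazide | Cc1ccc(cc1)S(=O)(=O)N/N=C/c1c(O)cc(OCc2ccccc2)cc1O
A1 | direct plan | 4,6-bis(benzyloxy)-3-[4-(benzyloxy)benzyl]-2-hydroxybenzaldehyde | O=Cc1c(OCc2ccccc2)cc(OCc2ccccc2)c(Cc2ccc(OCc3ccccc3)cc2)c1O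
A2 | direct plan | allyl 3-chloro-3-[4-(benzyloxy)phenyl]-2-oxopropanoate (racemic) | C=CCOC(=O)C(=O)C(Cl)c1ccc(OCc2ccccc2)cc1
A3 | direct plan | allyl 3-{3,5-bis(benzyloxy)-2-[4-(benzyloxy)benzyl]-6-formylphenoxy}-3-[4-(benzyloxy)phenyl]-2-oxopropanoate (racemic) | C=CCOC(=O)C(=O)C(Oc1c(C=O)c(OCc2ccccc2)cc(OCc2ccccc2)c1Cc1ccc(OCc2ccccc2)cc1)c1ccc(OCc2ccccc2)cc1
A4 | direct plan | allyl (2R,3R)-5,7-bis(benzyloxy)-8-[4-(benzyloxy)benzyl]-2-[4-(benzyloxy)phenyl]-3-hydroxy-4-oxochromane-3-carboxylate | O=C1c2c(OCc3ccccc3)cc(OCc3ccccc3)c(Cc3ccc(OCc4ccccc4)cc3)c2O[C@H](c2ccc(OCc3ccccc3)cc2)[C@]1(O)C(=O)OCC=C
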